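Decoding the SMILES gives the (2S) configuration, the natural flavanone series. The target is (2S)-5'-prenylhomoeriodictyol, C21H22O6.

Assumption: 5,7-dihydroxychromone (CAS 31721-94-5) and both enantiomers of MeO-F12-BIPHEP are treated as catalogue items.

## Retrosynthetic overview
1. Target ⇒ its tris-MOM ether. One mild acidic global deprotection comes last, with no base after C2 is set.
2. Tris-MOM flavanone ⇒ disconnect C2–C1' by Rh-catalysed asymmetric 1,4-addition of an arylboronic acid to 5,7-bis(MOM)chromone. This is the only stereo-defining step.
3. Arylboronic acid ⇒ aryl bromide (Li/Br exchange, borylation) ⇒ 4-bromo-2-methoxyphenol plus prenyl bromide (ortho-C-prenylation; the para site is blocked by Br).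
4. Ring order: no ring is built. The A/C bicycle is bought as the chromone and ring B as bromoguaiacol. Ring C is only converted from pyranone to (2S)-dihydropyranone.

## Forward route

**Step 1**
Reactants: 1, 4-bromo-2-methoxyphenol; 2, prenyl bromide (1-bromo-3-methylbut-2-ene)
Product: 3, 4-bromo-2-methoxy-6-(3-methylbut-2-en-1-yl)phenol
Conditions: NaH (1.05 equiv), PhMe, 0 °C → rt; then 2 (1.1 equiv), rt, 16 h
Reagents that add atoms: prenyl bromide, CC(C)=CCBr
Why: This is an ortho-C-alkylation of a tight sodium phenoxide ion pair in a non-polar solvent, where O-alkylation is suppressed, only one ortho carbon is free and para is blocked by Br, so a single C-prenyl isomer forms and the O-prenyl ether by-product is removed by chromatography.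

**Step 2**
Reactants: 3
Product: 4, 5-bromo-1-methoxy-2-(methoxymethoxy)-3-(3-methylbut-2-en-1-yl)benzene
Conditions: MOMCl (1.5 equiv), i-Pr2NEt (2 equiv), CH2Cl2, 0 °C → rt
Reagents that add atoms: chloromethyl methyl ether, COCCl
Why: This Williamson-type O-alkylation (MOM acetal formation) uses a small electrophile that reaches the di-ortho-substituted phenol, removes the acidic OH before lithiation, and leaves the aryl bromide and prenyl group untouched.

**Step 3**
Reactants: 4
Product: 5, [3-methoxy-4-(methoxymethoxy)-5-(3-methylbut-2-en-1-yl)phenyl]boronic acid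
Conditions: n-BuLi (1.1 equiv), THF, −78 °C, 20 min; B(Oi-Pr)3 (1.5 equiv), −78 °C → rt; sat. aq NH4Cl
Reagents that add atoms: triisopropyl borate, CC(C)OB(OC(C)C)OC(C)C; water, O
Why: Li/Br exchange followed by borate trapping and hydrolysis works because exchange at −78 °C outruns deprotonation of the benzylic/allylic CH2, and the near-neutral work-up preserves the MOM acetal.

**Step 4**
Reactants: 6, 5,7-dihydroxy-4H-chromen-4-one
Product: 7, 5,7-bis(methoxymethoxy)-4H-chromen-4-one
Conditions: NaH (2.6 equiv), MOMCl (3 equiv), DMF, 0 °C → rt
Reagents that add atoms: chloromethyl methyl ether, COCCl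
Why: This double phenoxide O-alkylation needs full deprotonation with NaH to free the chelated 5-OH, and masking both acidic OH groups prevents the chromone from becoming an unreactive anion in Step 5.

**Step 5**
Reactants: 7 (1.0 equiv); 5 (2.0 equiv)
Product: 8, (2S)-5,7-bis(methoxymethoxy)-2-[3-methoxy-4-(methoxymethoxy)-5-(3-methylbut-2-en-1-yl)phenyl]-2,3-dihydro-4H-chromen-4-one
Conditions: [RhCl(C2H4)2]2 (1.5 mol %), (S)-MeO-F12-BIPHEP (3.3 mol %), aq KOH (20 mol %), CH2Cl2/H2O 10:1, 25 °C, 24 h
Reagents that add atoms: none beyond reactant 5 (the C3–H comes from water)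
Why: In this Hayashi–Miyaura asymmetric 1,4-addition, the aryl–Rh(I) species on the (S)-biaryl diphosphine adds to the Re face of C2 (the same sense as (S)-BINAP giving (S)-3-arylcyclohexanone) to set the (2S) centre, and the electron-poor ligand lets the deactivated dialkoxychromone react at rt, where retro-oxa-Michael racemisation and Rh interaction with the trisubstituted prenyl alkene are negligible.
Control: check ee by chiral HPLC. In the CD spectrum, 2S shows a negative Cotton effect near 290 nm and a positive one near 330 nm. If the sense is inverted, use the (R)-ligand.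

**Step 6**
Reactants: 8
Product: 9, (2S)-5,7-dihydroxy-2-[4-hydroxy-3-methoxy-5-(3-methylbut-2-en-1-yl)phenyl]-2,3-dihydro-4H-chromen-4-one (target)
Conditions: HCl (ca. 1.5 M, from conc. aq HCl), MeOH/THF, 40 °C, 3–6 h (monitored); work-up at pH 5–6, no base
Reagents that add atoms: none
Why: Acid-catalysed acetal solvolysis removes all three phenolic MOM groups under conditions milder than those needed for prenyl-to-chroman cyclisation, and avoiding base leaves the C2 centre unscrambled because flavanones racemise through base-induced chalcone opening.

## Compound list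
1 | 4-bromo-2-methoxyphenol | COc1cc(Br)ccc1O | starting material
2 | prenyl bromide | CC(C)=CCBr | starting material
3 | 4-bromo-2-methoxy-6-prenylphenol | COc1cc(Br)cc(CC=C(C)C)c1O | intermediate
4 | 5-bromo-1-methoxy-2-(methoxymethoxy)-3-prenylbenzene | COCOc1c(OC)cc(Br)cc1CC=C(C)C | intermediate
5 | [3-methoxy-4-(methoxymethoxy)-5-prenylphenyl]boronic acid | COCOc1c(OC)cc(B(O)O)cc1CC=C(C)C | intermediate
6 | 5,7-dihydroxy-4H-chromen-4-one | O=c1ccoc2cc(O)cc(O)c12 | starting material
7 | 5,7-bis(methoxymethoxy)-4H-chromen-4-one | COCOc1cc(OCOC)c2c(=O)ccoc2c1 | intermediate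
8 | (2S)-tris-MOM-5'-prenylhomoeriodictyol | COc1cc([C@@H]2CC(=O)c3c(OCOC)cc(OCOC)cc3O2)cc(CC=C(C)C)c1OCOC | intermediate
9 | (2S)-5'-prenylhomoeriodictyol | COc1cc([C@@H]2CC(=O)c3c(O)cc(O)cc3O2)cc(CC=C(C)C)c1O | target

## Summary
Total steps: 6. Longest linear sequence: 5 (Steps 1 → 2 → 3 → 5 → 6).

**Steps most likely to fail, with fallbacks**
1. **Step 5.** The chromone is deactivated and the electron-rich boronic acid is prone to protodeboronation, so conversion or ee may be low.
   - Fallback: abandon the C2–aryl disconnection.
   - Quench the aryllithium from 4 with DMF to give the aldehyde, then run a Claisen–Schmidt condensation with 2-hydroxy-4,6-bis(methoxymethoxy)acetophenone.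
   - Close the ring with NaOAc (oxa-Michael) to give rac-8.
   - Resolve kinetically by Ru–TsDPEN asymmetric transfer hydrogenation. The 2R enantiomer is reduced to the cis-flavan-4-ol and (2S)-8 is recovered (≤50%).
2. **Step 1.** O-prenylation competes with C-prenylation, so the yield may be modest.
   - Fallback: directed ortho-metalation of guaiacol MOM ether (n-BuLi, then Cu(I) and prenyl bromide) places the prenyl group next to the OMOM.
   - Sterically controlled Ir-catalysed C–H borylation then occurs at the only position with no ortho neighbour, giving the pinacol ester analogue of 5 in the same number of steps.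
3. **Step 6.** Acid may cyclise the prenyl group onto the free 4'-OH to form a dimethylchroman, or erode the ee.
   - Fallback: change the protecting-group strategy to silyl ethers (TBS or TIPS on all three phenols, installed in Steps 2 and 4).
   - Remove them at the end with Et3N·3HF or AcOH-buffered TBAF, which avoids strong acid altogether.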